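The plan cuts the bibenzyl bridge at the bond between its CH2 and the 4-hydroxyphenyl ring. In one pot, 9-BBN hydroboration of a C5 vinyl group on the finished 2H-chromene and B-alkyl Suzuki–Miyaura coupling with unprotected 4-iodophenol form this sp3–sp2 bond. The step exploits the saturated two-carbon bridge between C5 of the benzopyran and the phenol ring: in the precursor it is a vinyl group, the only monosubstituted alkene, so the pyran C3=C4 and prenyl C=C bonds, which forbid any stilbene hydrogenation, stay untouched. The precursor, 5-ethenyl-2,2-dimethyl-7-prenyloxy-2H-chromene, is built from 3,5-dihydroxybenzaldehyde by propargyl ether Claisen annulation, O-prenylation and Wittig methylenation.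

Key step: step 5

Remark: the target has no stereocentre and no double bond of defined geometry, so no stereocontrol is needed; 9-BBN is drawn as its monomer although it is sold as the dimer or as a THF solution.

Step 1
Reactants: 1 3,5-dihydroxybenzaldehyde; 2 3-chloro-3-methylbut-1-yne
Product: 3 3-hydroxy-5-[(2-methylbut-3-yn-2-yl)oxy]benzaldehyde
Conditions: K2CO3, KI, CuI (cat.), DMF, 60 °C; 1 in twofold excess, recovered
Reagents that add atoms: none
Why: Copper-assisted Williamson-type O-propargylation of the phenoxide by the tertiary propargylic chloride should give the ether, and since 1 is symmetric only mono- against bis-alkylation has to be controlled, which the excess of 1 does.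

Step 2
Reactants: 3 3-hydroxy-5-[(2-methylbut-3-yn-2-yl)oxy]benzaldehyde
Product: 6 7-hydroxy-2,2-dimethyl-2H-chromene-5-carbaldehyde, via 2-allenylphenol 4 (not isolated), via ortho-quinone methide 5 (not isolated)
Conditions: PhNEt2, 180 °C, Ar
Reagents that add atoms: none
Why: Aromatic propargyl Claisen rearrangement ([3,3]), enolization to 4, 1,5-hydrogen shift to 5 and oxa-6π electrocyclization should give the 2,2-dimethylchromene, the shift going to the ring carbon between the ether and the formyl group because a meta acceptor (CHO) directs toward itself and a meta donor (OH) directs to its para position.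

Step 3
Reactants: 6 7-hydroxy-2,2-dimethyl-2H-chromene-5-carbaldehyde; 7 1-bromo-3-methylbut-2-ene (prenyl bromide)
Product: 8 2,2-dimethyl-7-[(3-methylbut-2-en-1-yl)oxy]-2H-chromene-5-carbaldehyde
Conditions: K2CO3, DMF, rt
Reagents that add atoms: none
Why: Williamson ether synthesis, in which SN2 attack of the only phenoxide on the primary allylic bromide in a polar aprotic medium should favour O- over C-prenylation.

Step 4
Reactants: 8 2,2-dimethyl-7-[(3-methylbut-2-en-1-yl)oxy]-2H-chromene-5-carbaldehyde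
Product: 9 5-ethenyl-2,2-dimethyl-7-[(3-methylbut-2-en-1-yl)oxy]-2H-chromene
Conditions: Ph3PCH3Br, KOtBu, THF, 0 °C to rt
Reagents that add atoms: methyltriphenylphosphonium bromide, C[P+](c1ccccc1)(c1ccccc1)c1ccccc1.[Br-]
Why: Wittig methylenation of the aryl aldehyde, the only electrophile present, with the non-stabilized ylide should give the styrene-type vinyl group.

Step 5
Reactants: 9 5-ethenyl-2,2-dimethyl-7-[(3-methylbut-2-en-1-yl)oxy]-2H-chromene; 10 9-borabicyclo[3.3.1]nonane (9-BBN); 11 4-iodophenol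
Product: 13 4-{2-[2,2-dimethyl-7-[(3-methylbut-2-en-1-yl)oxy]-2H-chromen-5-yl]ethyl}phenol, via B-alkyl-9-BBN 12 (not isolated)
Conditions: 10 (0.5 M in THF, slight excess), 0 °C to rt; then 11, PdCl2(dppf)·CH2Cl2 (5 mol %), 3 M aq K3PO4 (4 equiv), degassed DMF, 55 °C
Reagents that add atoms: none
Why: 9-BBN adds syn and anti-Markovnikov across the C5 vinyl group to give the primary alkylborane 12; base converts it into the hydroxyborate, Pd(0)/dppf inserts into the C–I bond of 11, the primary alkyl group passes from boron to palladium and reductive elimination forms the CH2–aryl bond. This is the one-pot hydroboration/B-alkyl Suzuki–Miyaura cross-coupling, an established sp3–sp2 fragment union. No ring is closed and no stereocentre is created. The step needs chemoselectivity among three alkenes and regioselectivity for the terminal carbon: the bulky 9-BBN should react with the monosubstituted vinyl group much faster than with the cis-disubstituted C3=C4 bond next to the gem-dimethyl C2 or with the trisubstituted prenyl alkene, and boron goes to the unhindered CH2. The wide bite angle of dppf should favour reductive elimination over β-hydride elimination, and the excess of phosphate covers the acidic phenol, which needs no protecting group.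

Compound list
1 | 3,5-dihydroxybenzaldehyde | O=Cc1cc(O)cc(O)c1 | starting material
2 | 3-chloro-3-methylbut-1-yne | C#CC(C)(C)Cl | starting material
3 | 3-hydroxy-5-[(2-methylbut-3-yn-2-yl)oxy]benzaldehyde | C#CC(C)(C)Oc1cc(O)cc(C=O)c1 | intermediate
4 | 3,5-dihydroxy-2-(3-methylbuta-1,2-dien-1-yl)benzaldehyde (2-allenylphenol) | CC(C)=C=Cc1c(O)cc(O)cc1C=O | intermediate
5 | (6Z)-3-hydroxy-6-(3-methylbut-2-en-1-ylidene)-5-oxocyclohexa-1,3-diene-1-carbaldehyde (ortho-quinone methide) | CC(C)=C/C=C1\C(=O)C=C(O)C=C1C=O | intermediate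
6 | 7-hydroxy-2,2-dimethyl-2H-chromene-5-carbaldehyde | O=Cc1cc(O)cc2OC(C)(C)C=Cc12 | intermediate
7 | 1-bromo-3-methylbut-2-ene (prenyl bromide) | CC(C)=CCBr | starting material
8 | 2,2-dimethyl-7-[(3-methylbut-2-en-1-yl)oxy]-2H-chromene-5-carbaldehyde | CC(C)=CCOc1cc(C=O)c2C=CC(C)(C)Oc2c1 | intermediate
9 | 5-ethenyl-2,2-dimethyl-7-[(3-methylbut-2-en-1-yl)oxy]-2H-chromene | CC(C)=CCOc1cc(C=C)c2C=CC(C)(C)Oc2c1 | intermediate
10 | 9-borabicyclo[3.3.1]nonane (9-BBN) | B1C2CCCC1CCC2 | starting material
11 | 4-iodophenol | Oc1ccc(I)cc1 | starting material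
12 | 9-{2-[2,2-dimethyl-7-[(3-methylbut-2-en-1-yl)oxy]-2H-chromen-5-yl]ethyl}-9-borabicyclo[3.3.1]nonane | CC(C)=CCOc1cc(CCB2C3CCCC2CCC3)c2C=CC(C)(C)Oc2c1 | intermediate
13 | 4-{2-[2,2-dimethyl-7-[(3-methylbut-2-en-1-yl)oxy]-2H-chromen-5-yl]ethyl}phenol | CC(C)=CCOc1cc(CCc2ccc(O)cc2)c2c(c1)OC(C)(C)C=C2 | target

Total step count: 5
Longest linear sequence: 5 steps (1 → 3 → 6 → 8 → 9 → 13)

Steps most likely to fail

Risk 1 (step 5, key step). Oxidative addition to the phenoxide form of 11 and transmetalation of the borate may be slow, so that protodeboronation and β-hydride elimination from the alkylpalladium species could take over. The fallback sets out from 9 and comes back at 13; it replaces the boron nucleophile by an organozinc and masks the phenol.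
- Hydroboration of 9 with 10 as before, then oxidation of 12 (NaBO3·4H2O, THF/H2O, rt), should give 2-[2,2-dimethyl-7-[(3-methylbut-2-en-1-yl)oxy]-2H-chromen-5-yl]ethan-1-ol F1.
- Appel iodination (PPh3, I2, imidazole, CH2Cl2, 0 °C) should give 5-(2-iodoethyl)-2,2-dimethyl-7-[(3-methylbut-2-en-1-yl)oxy]-2H-chromene F2.
- Zinc insertion (Zn dust, LiCl, THF, 30 °C) should give {2-[2,2-dimethyl-7-[(3-methylbut-2-en-1-yl)oxy]-2H-chromen-5-yl]ethyl}zinc iodide F3, used at once.
- Negishi coupling of this reagent with commercial 4-iodophenyl acetate (CC(=O)Oc1ccc(I)cc1; Pd(OAc)2, SPhos, THF, rt) should give 4-{2-[2,2-dimethyl-7-[(3-methylbut-2-en-1-yl)oxy]-2H-chromen-5-yl]ethyl}phenyl acetate F4.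
- Methanolysis (K2CO3, MeOH, rt) should then give 13.

Risk 2 (step 2). The [3,3] shift may partition between the two ortho positions, so that the regioisomeric 5-hydroxy-7-formyl chromene forms alongside 6. The fallback sets out from 7 and comes back at 9; its regiochemistry is fixed by the hydrogen-bonded 5-OH of a chromanone.
- Commercial 5,7-dihydroxy-2,2-dimethylchroman-4-one (CC1(C)CC(=O)c2c(O)cc(O)cc2O1) should be alkylated by 7 (K2CO3, DMF, rt) only at the non-chelated 7-OH, giving 5-hydroxy-2,2-dimethyl-7-[(3-methylbut-2-en-1-yl)oxy]chroman-4-one F5.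
- Triflation (Tf2O, pyridine, CH2Cl2, 0 °C) should give 2,2-dimethyl-7-[(3-methylbut-2-en-1-yl)oxy]-4-oxochroman-5-yl trifluoromethanesulfonate F6.
- Suzuki–Miyaura vinylation with potassium vinyltrifluoroborate (C=C[B-](F)(F)F.[K+]; PdCl2(dppf), Cs2CO3, THF/H2O, 70 °C) should give 5-ethenyl-2,2-dimethyl-7-[(3-methylbut-2-en-1-yl)oxy]chroman-4-one F7.
- Reduction (NaBH4, MeOH, 0 °C) should give racemic 5-ethenyl-2,2-dimethyl-7-[(3-methylbut-2-en-1-yl)oxy]chroman-4-ol F8.
- Mesylation–elimination (MsCl, Et3N, CH2Cl2, 0 °C to rt) should give 9.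

Risk 3 (step 1). Over-alkylation to the bis-ether and dehydrochlorination of the sluggish tertiary chloride may erode the mono-ether while the diol is kept in excess. The fallback sets out from 1 and 7 and comes back at 8; it reverses the order of the two O-alkylations.
- The clean SN2 prenylation of 1 with a deficit of 7 (K2CO3, DMF, rt) should give 3-hydroxy-5-[(3-methylbut-2-en-1-yl)oxy]benzaldehyde F9.
- The single remaining OH can then be driven to completion with excess 2 (K2CO3, KI, CuI, DMF, 60 °C), giving 3-[(2-methylbut-3-yn-2-yl)oxy]-5-[(3-methylbut-2-en-1-yl)oxy]benzaldehyde F10.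
- Heating in o-xylene at 140 °C, below the temperature at which the aryl prenyl ether rearranges, should give 8 by the same Claisen/electrocyclization cascade.

Further compounds
F1 | step 5 | 2-[2,2-dimethyl-7-[(3-methylbut-2-en-1-yl)oxy]-2H-chromen-5-yl]ethan-1-ol | CC(C)=CCOc1cc(CCO)c2C=CC(C)(C)Oc2c1
F2 | step 5 | 5-(2-iodoethyl)-2,2-dimethyl-7-[(3-methylbut-2-en-1-yl)oxy]-2H-chromene | CC(C)=CCOc1cc(CCI)c2C=CC(C)(C)Oc2c1
F3 | step 5 | {2-[2,2-dimethyl-7-[(3-methylbut-2-en-1-yl)oxy]-2H-chromen-5-yl]ethyl}zinc iodide | CC(C)=CCOc1cc(CC[Zn]I)c2C=CC(C)(C)Oc2c1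
F4 | step 5 | 4-{2-[2,2-dimethyl-7-[(3-methylbut-2-en-1-yl)oxy]-2H-chromen-5-yl]ethyl}phenyl acetate | CC(C)=CCOc1cc(CCc2ccc(OC(C)=O)cc2)c2C=CC(C)(C)Oc2c1
F5 | step 2 | 5-hydroxy-2,2-dimethyl-7-[(3-methylbut-2-en-1-yl)oxy]chroman-4-one | CC(C)=CCOc1cc(O)c2C(=O)CC(C)(C)Oc2c1
F6 | step 2 | 2,2-dimethyl-7-[(3-methylbut-2-en-1-yl)oxy]-4-oxochroman-5-yl trifluoromethanesulfonate | CC(C)=CCOc1cc(OS(=O)(=O)C(F)(F)F)c2C(=O)CC(C)(C)Oc2c1
F7 | step 2 | 5-ethenyl-2,2-dimethyl-7-[(3-methylbut-2-en-1-yl)oxy]chroman-4-one | CC(C)=CCOc1cc(C=C)c2C(=O)CC(C)(C)Oc2c1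
F8 | step 2 | racemic 5-ethenyl-2,2-dimethyl-7-[(3-methylbut-2-en-1-yl)oxy]chroman-4-ol | CC(C)=CCOc1cc(C=C)c2C(O)CC(C)(C)Oc2c1
F9 | step 1 | 3-hydroxy-5-[(3-methylbut-2-en-1-yl)oxy]benzaldehyde | CC(C)=CCOc1cc(O)cc(C=O)c1
F10 | step 1 | 3-[(2-methylbut-3-yn-2-yl)oxy]-5-[(3-methylbut-2-en-1-yl)oxy]benzaldehyde | C#CC(C)(C)Oc1cc(OCC=C(C)C)cc(C=O)c1
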